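**Assumption:** (R)- and (S)-but-3-en-2-ol (catalogue alcohols, ≥98% ee) are the bought chiral materials; the aryl Grignard reagents are made in the flask from the bought aryl bromides.

**Abbreviations:** TBS = tert-butyldimethylsilyl; Bn = benzyl; Tf = trifluoromethanesulfonyl. Ring A is the benzofuran arene that carries the styryl arm; ring B is the arene of the second dihydrobenzofuran. "Unit B" = the (2S,3S)-4-(benzyloxy)-2-[3,4-bis(benzyloxy)phenyl]-3-[3,5-bis(benzyloxy)phenyl]-2,3-dihydro-1-benzofuran-6-yl group.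

## Retrosynthetic overview

1. Target ⇐ global debenzylation of the heptabenzyl ether ⇐ Heck coupling of the ring A C6 triflate with 4-benzyloxystyrene (stilbene made last).
2. Each trans-2,3-diaryl-dihydrobenzofuran ⇐ ArMgBr addition to a 3-aryl lactol, then acid closure of the C2–O bond (C2 set trans by C3) ⇐ oxidative cleavage of an ortho-(1-arylbut-2-enyl)phenol.
3. That phenol ⇐ aromatic Claisen rearrangement of a 3,5-bis(silyloxy)phenyl (E)-4-arylbut-3-en-2-yl ether. The [3,3] shift forms the C3–C3a bond and transfers the carbinol stereocentre of but-3-en-2-ol to C3; the symmetric phloroglucinol ring makes both ortho positions equivalent.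
4. Ether ⇐ cross-metathesis of a styrene with the Mitsunobu ether of but-3-en-2-ol. The (R)-alcohol programs the (2S,3S) unit on ring B, the (S)-alcohol the (2R,3R) unit on ring A.
5. Ring order: dihydrofuran on ring B first (step 7); its C6 oxygen becomes triflate then vinyl; then dihydrofuran on ring A (step 14); then the stilbene.

## Route

**Step 1**
Reactants: 1 phloroglucinol
Product: 2 3,5-bis(tert-butyldimethylsilyloxy)phenol
Conditions: TBSCl (2.0 equiv), imidazole (4 equiv), DMF, 0 °C → rt; chromatography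
Reagents that add atoms: tert-butyldimethylsilyl chloride, CC(C)(C)[Si](C)(C)Cl
Why: Statistical silylation of the symmetric triol gives the bis-silyl ether (mono- and tris-silylated material is separated and recycled), leaving one phenol whose two ortho positions are equivalent and each flanked by oxygen.

**Step 2**
Reactants: 2 3,5-bis(tert-butyldimethylsilyloxy)phenol; 3 (R)-but-3-en-2-ol
Product: 4 (S)-1-(but-3-en-2-yloxy)-3,5-bis(tert-butyldimethylsilyloxy)benzene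
Conditions: PPh3, DIAD, THF, 0 °C → rt
Reagents that add atoms: none
Why: Mitsunobu etherification of the secondary allylic alcohol goes by SN2 with inversion, so the bought (R)-carbinol becomes the (S)-aryl ether (the minor achiral crotyl ether from SN2′ attack is removed by chromatography).

**Step 3**
Reactants: 5 3,5-bis(benzyloxy)benzaldehyde
Product: 6 1,3-bis(benzyloxy)-5-vinylbenzene
Conditions: Ph3PCH3Br, KOtBu, THF, 0 °C → rt
Reagents that add atoms: methyltriphenylphosphonium bromide, C[P+](c1ccccc1)(c1ccccc1)c1ccccc1.[Br-]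
Why: Wittig methylenation of the aldehyde gives the styrene needed as metathesis partner.

**Step 4**
Reactants: 4 (S)-butenyl aryl ether; 6 1,3-bis(benzyloxy)-5-vinylbenzene (2 equiv)
Product: 7 1-{[(2S,3E)-4-[3,5-bis(benzyloxy)phenyl]but-3-en-2-yl]oxy}-3,5-bis(tert-butyldimethylsilyloxy)benzene
Conditions: second-generation Hoveyda–Grubbs catalyst (5 mol %), 1,4-benzoquinone (10 mol %), CH2Cl2, 40 °C
Reagents that add atoms: none
Why: Olefin cross-metathesis of the styrene with the hindered terminal alkene is E-selective and leaves the allylic C–O stereocentre untouched, with benzoquinone suppressing ruthenium hydride isomerisation of the allyl ether.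

**Step 5**
Reactants: 7 (S,E)-aryl 4-arylbut-3-en-2-yl ether
Product: 9 2-{(1S,2E)-1-[3,5-bis(benzyloxy)phenyl]but-2-en-1-yl}-3,5-bis(tert-butyldimethylsilyloxy)phenol, via dienone 8 (not isolated)
Conditions: PhNEt2 (degassed), 170 °C, sealed tube
Reagents that add atoms: none
Why: The aromatic Claisen rearrangement ([3,3]-sigmatropic) goes through a chair transition state with the methyl group equatorial and forms the aryl–C bond on the face from which the oxygen leaves, so the (S)-C–O centre is transferred into the (S)-diarylmethine carbon with an E-propenyl group, and the symmetric ring can only be attacked at a carbon between two oxygens before the dienone enolises.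

**Step 6**
Reactants: 9 ortho-(1-arylbut-2-enyl)phenol
Product: 12 (3S)-3-[3,5-bis(benzyloxy)phenyl]-4,6-bis(tert-butyldimethylsilyloxy)-2,3-dihydro-1-benzofuran-2-ol (anomer mixture), via vicinal diol 10 (not isolated), via hydroxy aldehyde 11 (not isolated)
Conditions: OsO4 (2 mol %), NaIO4 (4 equiv), 2,6-lutidine, dioxane/H2O 3:1, rt
Reagents that add atoms: osmium tetroxide, O=[Os](=O)(=O)=O (catalytic; its oxygen is replenished by sodium periodate, [Na+].[O-]I(=O)(=O)=O, and water, O)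
Why: Lemieux–Johnson oxidation (dihydroxylation then periodate glycol cleavage) removes the propenyl terminus as acetaldehyde, and the aldehyde is trapped at once by the ortho phenol as the lactol, which protects the doubly benzylic stereocentre from enolisation.

**Step 7**
Reactants: 12 lactol; 13 4-bromo-1,2-bis(benzyloxy)benzene (as its Grignard reagent)
Product: 15 (2S,3S)-2-[3,4-bis(benzyloxy)phenyl]-3-[3,5-bis(benzyloxy)phenyl]-4,6-bis(tert-butyldimethylsilyloxy)-2,3-dihydro-1-benzofuran, via benzylic alcohol 14 (not isolated)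
Conditions: 13, Mg, THF (ArMgBr, 3.5 equiv); add 12, −20 → 0 °C; then HCl (4 M in dioxane), 0 °C → rt
Reagents that add atoms: none
Why: Grignard addition to the open aldehyde form of the lactol gives a benzylic alcohol that ionises in acid to a para-alkoxy-stabilised cation and is captured by the phenol (cationic cyclisation), the C3 aryl group steering the new C2 aryl trans under thermodynamic control so that C2 is (S).

**Step 8**
Reactants: 15 bis-silyl dihydrobenzofuran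
Product: 18 (2S,3S)-4-(benzyloxy)-2-[3,4-bis(benzyloxy)phenyl]-3-[3,5-bis(benzyloxy)phenyl]-2,3-dihydro-1-benzofuran-6-yl trifluoromethanesulfonate, via diol 16 (not isolated), via monotriflate 17 (not isolated)
Conditions: TBAF (2.1 equiv), THF, 0 °C; PhNTf2 (1.05 equiv), −78 → 0 °C; BnBr (2 equiv), rt; aq. NH4Cl work-up; under argon
Reagents that add atoms: N-phenylbis(trifluoromethanesulfonimide), O=S(=O)(N(c1ccccc1)S(=O)(=O)C(F)(F)F)C(F)(F)F; benzyl bromide, BrCc1ccccc1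
Why: Fluoride desilylation gives the bis-phenoxide, whose unhindered C6 oxygen is sulfonylated selectively by the bulky triflimide while the C4 oxygen, shielded by the neighbouring C3 aryl group, is left and then O-benzylated in the same flask.

**Step 9**
Reactants: 18 aryl triflate
Product: 19 (2S,3S)-4-(benzyloxy)-2-[3,4-bis(benzyloxy)phenyl]-3-[3,5-bis(benzyloxy)phenyl]-6-vinyl-2,3-dihydro-1-benzofuran
Conditions: vinylboronic acid pinacol ester (1.5 equiv), PdCl2(dppf) (5 mol %), K3PO4, dioxane/H2O, 80 °C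
Reagents that add atoms: vinylboronic acid pinacol ester, C=CB1OC(C)(C)C(C)(C)O1
Why: Suzuki–Miyaura coupling of the aryl triflate installs the styrene handle on ring B without touching the stereocentres.

**Step 10**
Reactants: 2 3,5-bis(tert-butyldimethylsilyloxy)phenol; 20 (S)-but-3-en-2-ol
Product: 21 (R)-1-(but-3-en-2-yloxy)-3,5-bis(tert-butyldimethylsilyloxy)benzene
Conditions: PPh3, DIAD, THF, 0 °C → rt
Reagents that add atoms: none
Why: The same Mitsunobu inversion as in step 2, applied to the other bought enantiomer, gives the (R)-ether that programs the opposite configuration needed on ring A.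

**Step 11**
Reactants: 19 vinyl dihydrobenzofuran; 21 (R)-butenyl aryl ether (3 equiv)
Product: 22 1-{[(2R,3E)-4-(unit B)but-3-en-2-yl]oxy}-3,5-bis(tert-butyldimethylsilyloxy)benzene
Conditions: second-generation Hoveyda–Grubbs catalyst (10 mol %), 1,4-benzoquinone (20 mol %), CH2Cl2, 40 °C
Reagents that add atoms: none
Why: E-selective olefin cross-metathesis joins the two halves at a position remote from all five stereocentres, the cheap ether being used in excess because it homodimerises slowly.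

**Step 12**
Reactants: 22 (R,E)-aryl 4-arylbut-3-en-2-yl ether
Product: 24 2-{(1R,2E)-1-(unit B)but-2-en-1-yl}-3,5-bis(tert-butyldimethylsilyloxy)phenol, via dienone 23 (not isolated)
Conditions: PhNEt2 (degassed), 170 °C, sealed tube
Reagents that add atoms: none
Why: The second aromatic Claisen rearrangement ([3,3]-sigmatropic, chair transition state, methyl equatorial) transfers the (R)-C–O centre into the (R)-diarylmethine carbon that becomes C3 of the ring A dihydrofuran, independently of the remote ring B stereocentres.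

**Step 13**
Reactants: 24 ortho-(1-arylbut-2-enyl)phenol
Product: 27 (3R)-3-(unit B)-4,6-bis(tert-butyldimethylsilyloxy)-2,3-dihydro-1-benzofuran-2-ol (anomer mixture), via vicinal diol 25 (not isolated), via hydroxy aldehyde 26 (not isolated)
Conditions: OsO4 (2 mol %), NaIO4 (4 equiv), 2,6-lutidine, dioxane/H2O 3:1, rt
Reagents that add atoms: osmium tetroxide, O=[Os](=O)(=O)=O (catalytic; its oxygen is replenished by sodium periodate, [Na+].[O-]I(=O)(=O)=O, and water, O)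
Why: Lemieux–Johnson cleavage of the only alkene gives the aldehyde, which is stored as the lactol exactly as in step 6.

**Step 14**
Reactants: 27 lactol; 28 1-(benzyloxy)-4-bromobenzene (as its Grignard reagent)
Product: 30 (2R,3R)-2-[4-(benzyloxy)phenyl]-3-(unit B)-4,6-bis(tert-butyldimethylsilyloxy)-2,3-dihydro-1-benzofuran, via benzylic alcohol 29 (not isolated)
Conditions: 28, Mg, THF (ArMgBr, 3.5 equiv); add 27, −20 → 0 °C; then HCl (4 M in dioxane), 0 °C, short contact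
Reagents that add atoms: none
Why: Grignard addition and acid-mediated cationic ring closure by the phenol give the trans ring under control of the (R)-C3 centre, so C2 is (R), and any diastereomer arising from incomplete chirality transfer is removed here by chromatography.

**Step 15**
Reactants: 30 bis-silyl bis-dihydrobenzofuran
Product: 32 (2R,3R)-2-[4-(benzyloxy)phenyl]-3-(unit B)-4-hydroxy-2,3-dihydro-1-benzofuran-6-yl trifluoromethanesulfonate, via diol 31 (not isolated)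
Conditions: TBAF (2.1 equiv), THF, 0 °C; PhNTf2 (1.0 equiv), −78 → 0 °C; aq. NH4Cl work-up; under argon
Reagents that add atoms: N-phenylbis(trifluoromethanesulfonimide), O=S(=O)(N(c1ccccc1)S(=O)(=O)C(F)(F)F)C(F)(F)F
Why: Desilylation and site-selective triflation of the unhindered C6 phenoxide, as in step 8, leave the hindered ring A C4 phenol free, as it is in the target.

**Step 16**
Reactants: 32 aryl triflate; 33 1-(benzyloxy)-4-vinylbenzene
Product: 34 (2R,3R)-2-[4-(benzyloxy)phenyl]-6-{(E)-2-[4-(benzyloxy)phenyl]ethenyl}-3-(unit B)-2,3-dihydro-1-benzofuran-4-ol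
Conditions: Pd(OAc)2 (10 mol %), PPh3 (25 mol %), LiCl, Et3N, DMF, 90 °C
Reagents that add atoms: none
Why: Mizoroki–Heck reaction of the aryl triflate with the styrene, run through the neutral chloride pathway, gives the linear E-stilbene and tolerates the free phenol.

**Step 17**
Reactants: 34 heptabenzyl ether
Product: 35 target, (2R,3R)-3-[(2S,3S)-2-(3,4-dihydroxyphenyl)-3-(3,5-dihydroxyphenyl)-4-hydroxy-2,3-dihydro-1-benzofuran-6-yl]-2-(4-hydroxyphenyl)-6-[(E)-2-(4-hydroxyphenyl)ethenyl]-2,3-dihydro-1-benzofuran-4-ol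
Conditions: BCl3 (1 M in CH2Cl2, 20 equiv), pentamethylbenzene (25 equiv), CH2Cl2, −78 → −40 °C; MeOH quench
Reagents that add atoms: none
Why: Lewis-acid debenzylation with pentamethylbenzene as benzyl cation scavenger removes all seven benzyl ethers at low temperature without reducing the stilbene, which hydrogenolysis would not spare.

## Compound list

1 | phloroglucinol (benzene-1,3,5-triol) | Oc1cc(O)cc(O)c1 | starting material
2 | 3,5-bis(tert-butyldimethylsilyloxy)phenol | Oc1cc(O[Si](C)(C)C(C)(C)C)cc(O[Si](C)(C)C(C)(C)C)c1 | intermediate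
3 | (R)-but-3-en-2-ol | C[C@@H](O)C=C | starting material
4 | (S)-1-(but-3-en-2-yloxy)-3,5-bis(tert-butyldimethylsilyloxy)benzene | C[C@H](Oc1cc(O[Si](C)(C)C(C)(C)C)cc(O[Si](C)(C)C(C)(C)C)c1)C=C | intermediate
5 | 3,5-bis(benzyloxy)benzaldehyde | O=Cc1cc(OCc2ccccc2)cc(OCc2ccccc2)c1 | starting material
6 | 1,3-bis(benzyloxy)-5-vinylbenzene | C=Cc1cc(OCc2ccccc2)cc(OCc2ccccc2)c1 | intermediate
7 | 1-{[(2S,3E)-4-[3,5-bis(benzyloxy)phenyl]but-3-en-2-yl]oxy}-3,5-bis(tert-butyldimethylsilyloxy)benzene | C[C@H](Oc1cc(O[Si](C)(C)C(C)(C)C)cc(O[Si](C)(C)C(C)(C)C)c1)/C=C/c1cc(OCc2ccccc2)cc(OCc2ccccc2)c1 | intermediate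
8 | (6R)-6-{(1R,2E)-1-[3,5-bis(benzyloxy)phenyl]but-2-en-1-yl}-3,5-bis(tert-butyldimethylsilyloxy)cyclohexa-2,4-dien-1-one | C/C=C/[C@@H](c1cc(OCc2ccccc2)cc(OCc2ccccc2)c1)[C@H]1C(=O)C=C(O[Si](C)(C)C(C)(C)C)C=C1O[Si](C)(C)C(C)(C)C | intermediate (not isolated)
9 | 2-{(1S,2E)-1-[3,5-bis(benzyloxy)phenyl]but-2-en-1-yl}-3,5-bis(tert-butyldimethylsilyloxy)phenol | C/C=C/[C@@H](c1cc(OCc2ccccc2)cc(OCc2ccccc2)c1)c1c(O)cc(O[Si](C)(C)C(C)(C)C)cc1O[Si](C)(C)C(C)(C)C | intermediate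
10 | (1S)-1-[3,5-bis(benzyloxy)phenyl]-1-[2-hydroxy-4,6-bis(tert-butyldimethylsilyloxy)phenyl]butane-2,3-diol (mixture at C2 and C3) | CC(O)C(O)[C@@H](c1cc(OCc2ccccc2)cc(OCc2ccccc2)c1)c1c(O)cc(O[Si](C)(C)C(C)(C)C)cc1O[Si](C)(C)C(C)(C)C | intermediate (not isolated)
11 | (2S)-2-[3,5-bis(benzyloxy)phenyl]-2-[2-hydroxy-4,6-bis(tert-butyldimethylsilyloxy)phenyl]acetaldehyde | O=C[C@@H](c1cc(OCc2ccccc2)cc(OCc2ccccc2)c1)c1c(O)cc(O[Si](C)(C)C(C)(C)C)cc1O[Si](C)(C)C(C)(C)C | intermediate (not isolated)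
12 | (3S)-3-[3,5-bis(benzyloxy)phenyl]-4,6-bis(tert-butyldimethylsilyloxy)-2,3-dihydro-1-benzofuran-2-ol (anomer mixture) | OC1Oc2cc(O[Si](C)(C)C(C)(C)C)cc(O[Si](C)(C)C(C)(C)C)c2[C@@H]1c1cc(OCc2ccccc2)cc(OCc2ccccc2)c1 | intermediate
13 | 4-bromo-1,2-bis(benzyloxy)benzene | Brc1ccc(OCc2ccccc2)c(OCc2ccccc2)c1 | starting material
14 | (2S)-1-[3,4-bis(benzyloxy)phenyl]-2-[3,5-bis(benzyloxy)phenyl]-2-[2-hydroxy-4,6-bis(tert-butyldimethylsilyloxy)phenyl]ethan-1-ol (C1 epimers) | OC(c1ccc(OCc2ccccc2)c(OCc2ccccc2)c1)[C@@H](c1cc(OCc2ccccc2)cc(OCc2ccccc2)c1)c1c(O)cc(O[Si](C)(C)C(C)(C)C)cc1O[Si](C)(C)C(C)(C)C | intermediate (not isolated)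
15 | (2S,3S)-2-[3,4-bis(benzyloxy)phenyl]-3-[3,5-bis(benzyloxy)phenyl]-4,6-bis(tert-butyldimethylsilyloxy)-2,3-dihydro-1-benzofuran | CC(C)(C)[Si](C)(C)Oc1cc(O[Si](C)(C)C(C)(C)C)c2c(c1)O[C@H](c1ccc(OCc3ccccc3)c(OCc3ccccc3)c1)[C@H]2c1cc(OCc2ccccc2)cc(OCc2ccccc2)c1 | intermediate
16 | (2S,3S)-2-[3,4-bis(benzyloxy)phenyl]-3-[3,5-bis(benzyloxy)phenyl]-2,3-dihydro-1-benzofuran-4,6-diol | Oc1cc(O)c2c(c1)O[C@H](c1ccc(OCc3ccccc3)c(OCc3ccccc3)c1)[C@H]2c1cc(OCc2ccccc2)cc(OCc2ccccc2)c1 | intermediate (not isolated)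
17 | (2S,3S)-2-[3,4-bis(benzyloxy)phenyl]-3-[3,5-bis(benzyloxy)phenyl]-4-hydroxy-2,3-dihydro-1-benzofuran-6-yl trifluoromethanesulfonate | O=S(=O)(Oc1cc(O)c2c(c1)O[C@H](c1ccc(OCc3ccccc3)c(OCc3ccccc3)c1)[C@H]2c1cc(OCc2ccccc2)cc(OCc2ccccc2)c1)C(F)(F)F | intermediate (not isolated)
18 | (2S,3S)-4-(benzyloxy)-2-[3,4-bis(benzyloxy)phenyl]-3-[3,5-bis(benzyloxy)phenyl]-2,3-dihydro-1-benzofuran-6-yl trifluoromethanesulfonate | O=S(=O)(Oc1cc(OCc3ccccc3)c2c(c1)O[C@H](c1ccc(OCc3ccccc3)c(OCc3ccccc3)c1)[C@H]2c1cc(OCc2ccccc2)cc(OCc2ccccc2)c1)C(F)(F)F | intermediate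
19 | (2S,3S)-4-(benzyloxy)-2-[3,4-bis(benzyloxy)phenyl]-3-[3,5-bis(benzyloxy)phenyl]-6-vinyl-2,3-dihydro-1-benzofuran | C=Cc1cc(OCc3ccccc3)c2c(c1)O[C@H](c1ccc(OCc3ccccc3)c(OCc3ccccc3)c1)[C@H]2c1cc(OCc2ccccc2)cc(OCc2ccccc2)c1 | intermediate
20 | (S)-but-3-en-2-ol | C[C@H](O)C=C | starting material
21 | (R)-1-(but-3-en-2-yloxy)-3,5-bis(tert-butyldimethylsilyloxy)benzene | C[C@@H](Oc1cc(O[Si](C)(C)C(C)(C)C)cc(O[Si](C)(C)C(C)(C)C)c1)C=C | intermediate
22 | 1-{[(2R,3E)-4-(unit B)but-3-en-2-yl]oxy}-3,5-bis(tert-butyldimethylsilyloxy)benzene | C[C@@H](Oc1cc(O[Si](C)(C)C(C)(C)C)cc(O[Si](C)(C)C(C)(C)C)c1)/C=C/c1cc(OCc3ccccc3)c2c(c1)O[C@H](c1ccc(OCc3ccccc3)c(OCc3ccccc3)c1)[C@H]2c1cc(OCc2ccccc2)cc(OCc2ccccc2)c1 | intermediate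
23 | (6S)-6-{(1S,2E)-1-(unit B)but-2-en-1-yl}-3,5-bis(tert-butyldimethylsilyloxy)cyclohexa-2,4-dien-1-one | C/C=C/[C@H](c1cc(OCc3ccccc3)c2c(c1)O[C@H](c1ccc(OCc3ccccc3)c(OCc3ccccc3)c1)[C@H]2c1cc(OCc2ccccc2)cc(OCc2ccccc2)c1)[C@@H]1C(=O)C=C(O[Si](C)(C)C(C)(C)C)C=C1O[Si](C)(C)C(C)(C)C | intermediate (not isolated)
24 | 2-{(1R,2E)-1-(unit B)but-2-en-1-yl}-3,5-bis(tert-butyldimethylsilyloxy)phenol | C/C=C/[C@H](c1cc(OCc3ccccc3)c2c(c1)O[C@H](c1ccc(OCc3ccccc3)c(OCc3ccccc3)c1)[C@H]2c1cc(OCc2ccccc2)cc(OCc2ccccc2)c1)c1c(O)cc(O[Si](C)(C)C(C)(C)C)cc1O[Si](C)(C)C(C)(C)C | intermediate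
25 | (1R)-1-(unit B)-1-[2-hydroxy-4,6-bis(tert-butyldimethylsilyloxy)phenyl]butane-2,3-diol (mixture at C2 and C3) | CC(O)C(O)[C@H](c1cc(OCc3ccccc3)c2c(c1)O[C@H](c1ccc(OCc3ccccc3)c(OCc3ccccc3)c1)[C@H]2c1cc(OCc2ccccc2)cc(OCc2ccccc2)c1)c1c(O)cc(O[Si](C)(C)C(C)(C)C)cc1O[Si](C)(C)C(C)(C)C | intermediate (not isolated)
26 | (2R)-2-(unit B)-2-[2-hydroxy-4,6-bis(tert-butyldimethylsilyloxy)phenyl]acetaldehyde | O=C[C@H](c1cc(OCc3ccccc3)c2c(c1)O[C@H](c1ccc(OCc3ccccc3)c(OCc3ccccc3)c1)[C@H]2c1cc(OCc2ccccc2)cc(OCc2ccccc2)c1)c1c(O)cc(O[Si](C)(C)C(C)(C)C)cc1O[Si](C)(C)C(C)(C)C | intermediate (not isolated)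
27 | (3R)-3-(unit B)-4,6-bis(tert-butyldimethylsilyloxy)-2,3-dihydro-1-benzofuran-2-ol (anomer mixture) | OC1Oc2cc(O[Si](C)(C)C(C)(C)C)cc(O[Si](C)(C)C(C)(C)C)c2[C@H]1c1cc(OCc3ccccc3)c2c(c1)O[C@H](c1ccc(OCc3ccccc3)c(OCc3ccccc3)c1)[C@H]2c1cc(OCc2ccccc2)cc(OCc2ccccc2)c1 | intermediate
28 | 1-(benzyloxy)-4-bromobenzene | Brc1ccc(OCc2ccccc2)cc1 | starting material
29 | (2R)-1-[4-(benzyloxy)phenyl]-2-(unit B)-2-[2-hydroxy-4,6-bis(tert-butyldimethylsilyloxy)phenyl]ethan-1-ol (C1 epimers) | OC(c1ccc(OCc2ccccc2)cc1)[C@H](c1cc(OCc3ccccc3)c2c(c1)O[C@H](c1ccc(OCc3ccccc3)c(OCc3ccccc3)c1)[C@H]2c1cc(OCc2ccccc2)cc(OCc2ccccc2)c1)c1c(O)cc(O[Si](C)(C)C(C)(C)C)cc1O[Si](C)(C)C(C)(C)C | intermediate (not isolated)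
30 | (2R,3R)-2-[4-(benzyloxy)phenyl]-3-(unit B)-4,6-bis(tert-butyldimethylsilyloxy)-2,3-dihydro-1-benzofuran | CC(C)(C)[Si](C)(C)Oc1cc(O[Si](C)(C)C(C)(C)C)c2c(c1)O[C@@H](c1ccc(OCc3ccccc3)cc1)[C@@H]2c1cc(OCc3ccccc3)c2c(c1)O[C@H](c1ccc(OCc3ccccc3)c(OCc3ccccc3)c1)[C@H]2c1cc(OCc2ccccc2)cc(OCc2ccccc2)c1 | intermediate
31 | (2R,3R)-2-[4-(benzyloxy)phenyl]-3-(unit B)-2,3-dihydro-1-benzofuran-4,6-diol | Oc1cc(O)c2c(c1)O[C@@H](c1ccc(OCc3ccccc3)cc1)[C@@H]2c1cc(OCc3ccccc3)c2c(c1)O[C@H](c1ccc(OCc3ccccc3)c(OCc3ccccc3)c1)[C@H]2c1cc(OCc2ccccc2)cc(OCc2ccccc2)c1 | intermediate (not isolated)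
32 | (2R,3R)-2-[4-(benzyloxy)phenyl]-3-(unit B)-4-hydroxy-2,3-dihydro-1-benzofuran-6-yl trifluoromethanesulfonate | O=S(=O)(Oc1cc(O)c2c(c1)O[C@@H](c1ccc(OCc3ccccc3)cc1)[C@@H]2c1cc(OCc3ccccc3)c2c(c1)O[C@H](c1ccc(OCc3ccccc3)c(OCc3ccccc3)c1)[C@H]2c1cc(OCc2ccccc2)cc(OCc2ccccc2)c1)C(F)(F)F | intermediate
33 | 1-(benzyloxy)-4-vinylbenzene | C=Cc1ccc(OCc2ccccc2)cc1 | starting material
34 | (2R,3R)-2-[4-(benzyloxy)phenyl]-6-{(E)-2-[4-(benzyloxy)phenyl]ethenyl}-3-(unit B)-2,3-dihydro-1-benzofuran-4-ol | O(Cc4ccccc4)c1ccc(/C=C/c2cc(O)c3c(c2)O[C@@H](c2ccc(OCc4ccccc4)cc2)[C@@H]3c2cc(OCc4ccccc4)c3c(c2)O[C@H](c2ccc(OCc4ccccc4)c(OCc4ccccc4)c2)[C@H]3c2cc(OCc4ccccc4)cc(OCc4ccccc4)c2)cc1 | intermediate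
35 | CNP0107857.3 | Oc1ccc(/C=C/c2cc(O)c3c(c2)O[C@@H](c2ccc(O)cc2)[C@@H]3c2cc(O)c3c(c2)O[C@H](c2ccc(O)c(O)c2)[C@H]3c2cc(O)cc(O)c2)cc1 | target

## Step count and weak points

Total: 17 steps. Longest linear sequence: 15 steps (steps 1, 2, 4–9, 11–17).

**Step 5 (the same operation recurs as step 12).** The thermal rearrangement of the cinnamyl-type ether 7 may ionise and lose enantiomeric purity, or stall. The fallback makes the same diarylmethine centre by a copper-mediated anti-SN2′ arylation; it sets out from 1, 3 and 6 and comes back to the route at 16.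

- Phloroglucinol 1 is converted (MOMCl, iPr2NEt, CH2Cl2) into 1,3,5-tris(methoxymethoxy)benzene F1.
- Cross-metathesis of 6 with free (R)-but-3-en-2-ol 3 (second-generation Hoveyda–Grubbs catalyst) gives (2R,3E)-4-[3,5-bis(benzyloxy)phenyl]but-3-en-2-ol F2.
- Picolinic acid, DCC and DMAP give (2R,3E)-4-[3,5-bis(benzyloxy)phenyl]but-3-en-2-yl pyridine-2-carboxylate F3.
- F1 is lithiated between two MOM ethers (n-BuLi, THF, 0 °C), transmetallated (MgBr2·OEt2, then CuBr·SMe2) and added to F3 at −78 → 0 °C. The picolinate directs the aryl group to the γ-carbon anti to the leaving group. Because the carbinol is used here with retention, this gives the same (S)-configured carbon as in 9, in 2-{(1S,2E)-1-[3,5-bis(benzyloxy)phenyl]but-2-en-1-yl}-1,3,5-tris(methoxymethoxy)benzene F4.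
- Lemieux–Johnson cleavage as in step 6 gives (2S)-2-[3,5-bis(benzyloxy)phenyl]-2-[2,4,6-tris(methoxymethoxy)phenyl]acetaldehyde F5. It has no lactol to protect it and is used crude and cold.
- The Grignard reagent from 13 gives (2S)-1-[3,4-bis(benzyloxy)phenyl]-2-[3,5-bis(benzyloxy)phenyl]-2-[2,4,6-tris(methoxymethoxy)phenyl]ethan-1-ol F6.
- HCl in MeOH removes the three MOM groups and closes the trans-dihydrofuran to give diol 16, which is triflated and benzylated as in the last two stages of step 8 (with K2CO3 as base).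

**Step 8.** The triflimide may not discriminate well enough between the C6 and C4 phenoxides. The fallback moves the selectivity to the cross-coupling; it sets out from 15 and comes back at 19.

- Desilylation (TBAF) and exhaustive triflation (Tf2O, pyridine) give (2S,3S)-2-[3,4-bis(benzyloxy)phenyl]-3-[3,5-bis(benzyloxy)phenyl]-2,3-dihydro-1-benzofuran-4,6-diyl bis(trifluoromethanesulfonate) F7.
- Suzuki coupling with one equivalent of vinylboronic acid pinacol ester (Pd(PPh3)4, K3PO4) reacts first at the unhindered C6 triflate to give (2S,3S)-2-[3,4-bis(benzyloxy)phenyl]-3-[3,5-bis(benzyloxy)phenyl]-6-vinyl-2,3-dihydro-1-benzofuran-4-yl trifluoromethanesulfonate F8.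
- The remaining hindered triflate is hydrolysed with Et4NOH in dioxane to (2S,3S)-2-[3,4-bis(benzyloxy)phenyl]-3-[3,5-bis(benzyloxy)phenyl]-6-vinyl-2,3-dihydro-1-benzofuran-4-ol F9.
- Benzylation (BnBr, K2CO3, DMF) gives 19.

**Step 17.** BCl3 may ionise the C2–O bonds of the electron-rich dihydrobenzofurans, and the scavenger could then trap the ring-opened cation. The fallback removes the benzyl groups before the alkene exists and ends with an ester cleavage; it sets out from 32 and comes back at 35.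

- Neutral hydrogenolysis of 32 (H2, 1 atm, Pd/C, EtOAc/MeOH; the aryl triflate is expected to survive without added base) gives (2R,3R)-3-[(2S,3S)-2-(3,4-dihydroxyphenyl)-3-(3,5-dihydroxyphenyl)-4-hydroxy-2,3-dihydro-1-benzofuran-6-yl]-4-hydroxy-2-(4-hydroxyphenyl)-2,3-dihydro-1-benzofuran-6-yl trifluoromethanesulfonate F10.
- Ac2O and pyridine give its heptaacetate F11.
- Heck coupling with 4-acetoxystyrene (Pd(OAc)2, PPh3, LiCl, Et3N, DMF, 90 °C) gives the octaacetate of the target F12.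
- K2CO3 in MeOH at 0 °C under argon cleaves the acetates to 35.

## Further compounds

F1 | step 5 | 1,3,5-tris(methoxymethoxy)benzene | COCOc1cc(OCOC)cc(OCOC)c1
F2 | step 5 | (2R,3E)-4-[3,5-bis(benzyloxy)phenyl]but-3-en-2-ol | C[C@@H](O)/C=C/c1cc(OCc2ccccc2)cc(OCc2ccccc2)c1
F3 | step 5 | (2R,3E)-4-[3,5-bis(benzyloxy)phenyl]but-3-en-2-yl pyridine-2-carboxylate | C[C@@H](OC(=O)c1ccccn1)/C=C/c1cc(OCc2ccccc2)cc(OCc2ccccc2)c1
F4 | step 5 | 2-{(1S,2E)-1-[3,5-bis(benzyloxy)phenyl]but-2-en-1-yl}-1,3,5-tris(methoxymethoxy)benzene | C/C=C/[C@@H](c1cc(OCc2ccccc2)cc(OCc2ccccc2)c1)c1c(OCOC)cc(OCOC)cc1OCOC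
F5 | step 5 | (2S)-2-[3,5-bis(benzyloxy)phenyl]-2-[2,4,6-tris(methoxymethoxy)phenyl]acetaldehyde | O=C[C@@H](c1cc(OCc2ccccc2)cc(OCc2ccccc2)c1)c1c(OCOC)cc(OCOC)cc1OCOC
F6 | step 5 | (2S)-1-[3,4-bis(benzyloxy)phenyl]-2-[3,5-bis(benzyloxy)phenyl]-2-[2,4,6-tris(methoxymethoxy)phenyl]ethan-1-ol (C1 epimers) | OC(c1ccc(OCc2ccccc2)c(OCc2ccccc2)c1)[C@@H](c1cc(OCc2ccccc2)cc(OCc2ccccc2)c1)c1c(OCOC)cc(OCOC)cc1OCOC
F7 | step 8 | (2S,3S)-2-[3,4-bis(benzyloxy)phenyl]-3-[3,5-bis(benzyloxy)phenyl]-2,3-dihydro-1-benzofuran-4,6-diyl bis(trifluoromethanesulfonate) | O=S(=O)(Oc1cc(OS(=O)(=O)C(F)(F)F)c2c(c1)O[C@H](c1ccc(OCc3ccccc3)c(OCc3ccccc3)c1)[C@H]2c1cc(OCc2ccccc2)cc(OCc2ccccc2)c1)C(F)(F)F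
F8 | step 8 | (2S,3S)-2-[3,4-bis(benzyloxy)phenyl]-3-[3,5-bis(benzyloxy)phenyl]-6-vinyl-2,3-dihydro-1-benzofuran-4-yl trifluoromethanesulfonate | C=Cc1cc(OS(=O)(=O)C(F)(F)F)c2c(c1)O[C@H](c1ccc(OCc3ccccc3)c(OCc3ccccc3)c1)[C@H]2c1cc(OCc2ccccc2)cc(OCc2ccccc2)c1
F9 | step 8 | (2S,3S)-2-[3,4-bis(benzyloxy)phenyl]-3-[3,5-bis(benzyloxy)phenyl]-6-vinyl-2,3-dihydro-1-benzofuran-4-ol | C=Cc1cc(O)c2c(c1)O[C@H](c1ccc(OCc3ccccc3)c(OCc3ccccc3)c1)[C@H]2c1cc(OCc2ccccc2)cc(OCc2ccccc2)c1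
F10 | step 17 | (2R,3R)-3-[(2S,3S)-2-(3,4-dihydroxyphenyl)-3-(3,5-dihydroxyphenyl)-4-hydroxy-2,3-dihydro-1-benzofuran-6-yl]-4-hydroxy-2-(4-hydroxyphenyl)-2,3-dihydro-1-benzofuran-6-yl trifluoromethanesulfonate | O=S(=O)(Oc1cc(O)c2c(c1)O[C@@H](c1ccc(O)cc1)[C@@H]2c1cc(O)c2c(c1)O[C@H](c1ccc(O)c(O)c1)[C@H]2c1cc(O)cc(O)c1)C(F)(F)F
F11 | step 17 | heptaacetate of F10 | O=S(=O)(Oc1cc(OC(C)=O)c2c(c1)O[C@@H](c1ccc(OC(C)=O)cc1)[C@@H]2c1cc(OC(C)=O)c2c(c1)O[C@H](c1ccc(OC(C)=O)c(OC(C)=O)c1)[C@H]2c1cc(OC(C)=O)cc(OC(C)=O)c1)C(F)(F)F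
F12 | step 17 | octaacetate of 35 | CC(=O)Oc1ccc(/C=C/c2cc(OC(C)=O)c3c(c2)O[C@@H](c2ccc(OC(C)=O)cc2)[C@@H]3c2cc(OC(C)=O)c3c(c2)O[C@H](c2ccc(OC(C)=O)c(OC(C)=O)c2)[C@H]3c2cc(OC(C)=O)cc(OC(C)=O)c2)cc1
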